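**Retrosynthetic overview**
- The target is cut at both ring–CH2–ring bonds. Each bridge is one C1 unit (formaldehyde) between an outer dienone ring (propionylfilicinic acid, used twice) and the central aromatic ring (2,4,6-trihydroxybutyrophenone).
- Outer ring: hexane-2,4-dione 1 and dimethyl 2,2-dimethylmalonate 2 give the gem-dimethyl tetraketide ester 3, which closes by a polyketide-style Claisen condensation to 4 in the same pot.
- Central ring: triacetic acid lactone 5 and methyl butanoate 6 give pyrone 7, which is opened to the linear tetraketide ester 8 and closed by Claisen condensation to 9.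
- Ring order: the outer ring (step 1) and the central ring (steps 2–3) are made independently; the three rings are joined last by two methylene bridges (step 4, through 10 and 11 to 12).

Assumption: the target has no stereocentre (the ring carbons carrying two methyl groups are not stereogenic), so it is one achiral compound and no stereocontrol is needed; tautomers are drawn as in the given SMILES.

**Step 1**
Reactants: 1 hexane-2,4-dione; 2 dimethyl 2,2-dimethylmalonate
Product: 4 propionylfilicinic acid (3,5-dihydroxy-4,4-dimethyl-2-propanoylcyclohexa-2,5-dien-1-one), via triketo ester 3 (not isolated)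
Conditions: LiN(iPr)2 (2.1 equiv), THF, −78 → 0 °C; 2 (1.0 equiv), −78 → 0 °C; LiN(iPr)2 (1.1 equiv), 0 → 65 °C, 3 h; 1 M HCl
Reagents that add atoms: none
Why: Proposed new method: the kinetic 1,3-dianion of 1 (second deprotonation at CH3, not at the ethyl CH2) is acylated at its terminal carbon by one ester group of the non-enolisable diester 2, and the resulting triketo ester 3, deprotonated again, closes by a 6-exo Claisen (Dieckmann-type) attack of C-6 on the second ester, mirroring the C6-to-C1 Claisen cyclisation of a polyketide synthase, with the quaternary C-2 ruling out the competing aldol mode and the doubly stabilised dianion of 4 acting as thermodynamic sink (any O-cyclised pyranone is reopened by the liberated methoxide); the closest known reaction types are the terminal acylation of β-diketone dianions by esters to 1,3,5-triketones and the base-mediated Claisen cyclisation of 3,5,7-triketo esters to acylphloroglucinols, and no stereocentre is formed.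

**Step 2**
Reactants: 5 4-hydroxy-6-methyl-2H-pyran-2-one (triacetic acid lactone); 6 methyl butanoate
Product: 7 4-hydroxy-6-(2-oxopentyl)-2H-pyran-2-one
Conditions: LiN(iPr)2 (3.1 equiv), THF–DMPU, −78 → −20 °C; 6 (1.0 equiv), −78 → 0 °C; 1 M HCl
Reagents that add atoms: none
Why: Claisen-type C-acylation of the pyrone dianion, whose second deprotonation occurs at the vinylogous 6-methyl group, with the third equivalent of base holding the more acidic product as its enolate so that it is not acylated again; no stereocentre is formed.

**Step 3**
Reactants: 7 4-hydroxy-6-(2-oxopentyl)-2H-pyran-2-one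
Product: 9 1-(2,4,6-trihydroxyphenyl)butan-1-one, via tetraketide ester 8 (not isolated)
Conditions: Mg(OMe)2 (5 equiv), MeOH, reflux, 16 h; 2 M HCl
Reagents that add atoms: none
Why: Biomimetic polyketide Claisen (Dieckmann-type) cyclisation, in which methoxide opens the pyrone to the methyl ester 8 and its magnesium chelate closes C-6 onto the ester carbon and aromatises by enolisation, the ester (rather than a carboxylate, which would force the aldol/resorcylic mode) being what makes the acylphloroglucinol mode available; no stereocentre is formed.

**Step 4**
Reactants: 9 1-(2,4,6-trihydroxyphenyl)butan-1-one; 4 propionylfilicinic acid (3.0 equiv)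
Product: 12 2,2'-[(5-butanoyl-2,4,6-trihydroxy-1,3-phenylene)bis(methylene)]bis(3,5-dihydroxy-4,4-dimethyl-6-propanoylcyclohexa-2,5-dien-1-one), via methylidene enedione 10 (not isolated), via mono-bridged dimer 11 (not isolated)
Conditions: 37% aq. CH2O (2.5 equiv), 1% aq. KOH, 0 °C → rt, 30 min; 1 M HCl
Reagents that add atoms: formaldehyde, C=O
Why: Knoevenagel-type condensation of formaldehyde at the single free ring CH of the filicinate gives the enedione 10, which is captured in a Michael addition by the two free nuclear positions of the phloroglucinolate one after the other (the classical methylene bridging of acylphloroglucinols), and since 4 can only cap while 9 has exactly two reactive carbons the 2:1 adduct is the end-point; no stereocentre is formed.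

**Compound list**
1 | hexane-2,4-dione | CCC(=O)CC(C)=O | starting material
2 | dimethyl 2,2-dimethylmalonate | COC(=O)C(C)(C)C(=O)OC | starting material
3 | methyl 2,2-dimethyl-3,5,7-trioxononanoate | CCC(=O)CC(=O)CC(=O)C(C)(C)C(=O)OC | intermediate
4 | propionylfilicinic acid (3,5-dihydroxy-4,4-dimethyl-2-propanoylcyclohexa-2,5-dien-1-one) | CCC(=O)C1=C(O)C(C)(C)C(O)=CC1=O | intermediate
5 | 4-hydroxy-6-methyl-2H-pyran-2-one (triacetic acid lactone) | CC1=CC(O)=CC(=O)O1 | starting material
6 | methyl butanoate | CCCC(=O)OC | starting material
7 | 4-hydroxy-6-(2-oxopentyl)-2H-pyran-2-one | CCCC(=O)CC1=CC(O)=CC(=O)O1 | intermediate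
8 | methyl 3,5,7-trioxodecanoate (as its magnesium chelate) | CCCC(=O)CC(=O)CC(=O)CC(=O)OC | intermediate
9 | 1-(2,4,6-trihydroxyphenyl)butan-1-one | CCCC(=O)c1c(O)cc(O)cc1O | intermediate
10 | 3-hydroxy-4,4-dimethyl-6-methylidene-2-propanoylcyclohex-2-ene-1,5-dione | CCC(=O)C1=C(O)C(C)(C)C(=O)C(=C)C1=O | intermediate
11 | 2-[(3-butanoyl-2,4,6-trihydroxyphenyl)methyl]-3,5-dihydroxy-4,4-dimethyl-6-propanoylcyclohexa-2,5-dien-1-one | CCCC(=O)c1c(O)cc(O)c(CC2=C(O)C(C)(C)C(O)=C(C(=O)CC)C2=O)c1O | intermediate
12 | 2,2'-[(5-butanoyl-2,4,6-trihydroxy-1,3-phenylene)bis(methylene)]bis(3,5-dihydroxy-4,4-dimethyl-6-propanoylcyclohexa-2,5-dien-1-one) | CCCC(=O)c1c(O)c(CC2=C(O)C(C)(C)C(O)=C(C(=O)CC)C2=O)c(O)c(CC2=C(O)C(C)(C)C(O)=C(C(=O)CC)C2=O)c1O | target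

**Totals**
Total step count: 4. Longest linear sequence: 3 steps (5 → 7 → 9 → 12).

**Steps most likely to fail, with fallbacks**

Step 1 (one-pot acylation and ring closure). The risks are partial deprotonation at the ethyl CH2, slow attack on the hindered diester, and O- instead of C-cyclisation. The fallback closes the ring before the acyl group is present and sets out from 2. A crossed Claisen condensation of 2 with the lithium enolate of acetone (LiN(iPr)2, THF, −78 °C) gives methyl 2,2-dimethyl-3,5-dioxohexanoate F1. Its dianion (NaH, then LiN(iPr)2, THF, 0 °C → reflux) closes through the terminal carbon onto the ester to give filicinic acid (3,5-dihydroxy-4,4-dimethylcyclohexa-2,5-dien-1-one) F2. Friedel–Crafts-type C-propionylation of F2 (propanoyl chloride, AlCl3, nitrobenzene, rt) returns to the route at 4.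

Step 3 (Claisen versus aldol closure of the tetraketide). The risks are aldol closure to the resorcylate ester or simple re-lactonisation; the same fallback also bypasses step 2. It builds the ring without the acyl chain, where no aldol mode giving a six-membered ring exists, and sets out from 5. Methanolysis of 5 with Mg(OMe)2 in MeOH gives methyl 3,5-dioxohexanoate F3. F3 is cyclised through its terminal carbanion (NaH or sodium metal, diglyme, 150–185 °C) to phloroglucinol (benzene-1,3,5-triol) F4. Friedel–Crafts butyrylation of F4 (butanoyl chloride, AlCl3, nitrobenzene/CS2, rt) returns to the route at 9.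

Step 4 (double methylene bridging). The risk is a statistical mixture: the homodimer of 4 (albaspidin type), the mono-bridged 11, and scrambling by methylene exchange in alkali. The fallback fixes the electrophilic CH2 groups on the central ring first and sets out from 9. Mannich reaction of 9 with bis(dimethylamino)methane (2.2 equiv, EtOH, rt) gives the bis-Mannich base 1-{3,5-bis[(dimethylamino)methyl]-2,4,6-trihydroxyphenyl}butan-1-one F5. Heating F5 with 4 (2.2 equiv) in dioxane at 90 °C expels dimethylamine to form ortho-quinone methides on the central ring only. These are captured by the enol of 4 in a Michael addition, so no homodimer of 4 can form, and the route is rejoined at 12.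

**Further compounds**
F1 | step 1 | methyl 2,2-dimethyl-3,5-dioxohexanoate | CC(=O)CC(=O)C(C)(C)C(=O)OC
F2 | step 1 | filicinic acid (3,5-dihydroxy-4,4-dimethylcyclohexa-2,5-dien-1-one) | CC1(C)C(O)=CC(=O)C=C1O
F3 | step 3 | methyl 3,5-dioxohexanoate | CC(=O)CC(=O)CC(=O)OC
F4 | step 3 | phloroglucinol (benzene-1,3,5-triol) | Oc1cc(O)cc(O)c1
F5 | step 4 | 1-{3,5-bis[(dimethylamino)methyl]-2,4,6-trihydroxyphenyl}butan-1-one | CCCC(=O)c1c(O)c(CN(C)C)c(O)c(CN(C)C)c1O
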